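The 3(2H)-furanone is read as a cyclised α'-hydroxy ynone: its C1–C2 bond (ketone carbon to vinylic CH, germacrane numbering) is also a bond of the ten-membered carbocycle, and its O–C3 bond (ring oxygen to enol-ether carbon) is the ether bridge from C10. One operation therefore closes both rings from a monocyclic α-methylene-γ-butyrolactone carrying an α-silyloxy acid chloride arm on C8 and a (Z)-enyne arm on C7: intramolecular PdCl2(PPh3)2/CuI acyl–alkynyl coupling forms C1–C2, and fluoride release of the C10 oxygen triggers 5-endo-dig addition to C3. The precursor comes from an indium Barbier union of a bromomethyl butenolide with a (Z)-enynal, which sets C6 and C7; the epoxy ester is attached last.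

Key step: step 10

Remark: skeletal atoms carry germacrane numbers (C1 furanone C=O, C2 furanone CH, C3 furanone C–O, C4=C5 the Z alkene, C6 acyloxy carbon, C7/C8 lactone ring fusion, C9 CH2, C10 quaternary carbon, C11–C13 methylene lactone); the ester is the cis-dimethyl (2S,3R)-epoxide, as the target structure requires.

Step 1
Reactants: 1 4-phenylbut-3-yn-2-one
Product: 2 trimethyl[(4-phenylbut-1-en-3-yn-2-yl)oxy]silane
Conditions: TMSOTf, Et3N, Et2O, 0 °C
Reagents that add atoms: trimethylsilyl triflate, C[Si](C)(C)OS(=O)(=O)C(F)(F)F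
Why: Soft enolisation of the methyl ketone, the only enolisable position, gives the silyl enol ether (enol silane formation for a Mukaiyama aldol).

Step 2
Reactants: 2 trimethyl[(4-phenylbut-1-en-3-yn-2-yl)oxy]silane; 3 tert-butyl 2-oxopropanoate (tert-butyl pyruvate)
Product: 4 tert-butyl (2R)-2-methyl-4-oxo-6-phenyl-2-[(trimethylsilyl)oxy]hex-5-ynoate
Conditions: Cu(OTf)2 (10 mol%), (R,R)-2,2'-isopropylidenebis(4-tert-butyl-2-oxazoline) (11 mol%), THF, −78 °C; filtration through silica without acid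
Reagents that add atoms: none
Why: Catalytic enantioselective Mukaiyama aldol addition to the pyruvate held in a square-planar Cu chelate whose tert-butyl groups leave one ketone face open; the (R,R)-ligand is chosen so that the tertiary carbinol (C10) forms R, and silyl transfer delivers the TMS ether.

Step 3
Reactants: 4 tert-butyl (2R)-2-methyl-4-oxo-6-phenyl-2-[(trimethylsilyl)oxy]hex-5-ynoate
Product: 6 tert-butyl (2R,4S)-2,4-dihydroxy-2-methyl-6-phenylhex-5-ynoate, via TMS-ether propargylic alcohol 5 (not isolated)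
Conditions: Ru[(S,S)-TsDPEN](p-cymene) (1 mol%), i-PrOH, 25 °C; then 1 M HCl, THF, 0 °C
Reagents that add atoms: none
Why: Noyori asymmetric transfer hydrogenation, in which the catalyst tells the alkynyl from the alkyl flank and the (S,S)-complex should give the 4S carbinol (C8) under reagent control; the silyl ether keeps the β-oxygen from adding 6-endo to the ynone and is then removed by dilute acid.

Step 4
Reactants: 6 tert-butyl (2R,4S)-2,4-dihydroxy-2-methyl-6-phenylhex-5-ynoate
Product: 7 tert-butyl (2R,4S,5Z)-2,4-dihydroxy-2-methyl-6-phenylhex-5-enoate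
Conditions: H2 (1 atm), Pd/CaCO3 poisoned with Pb(OAc)2, quinoline, EtOAc, 25 °C
Reagents that add atoms: none
Why: Lindlar-type syn semi-hydrogenation gives the Z alkene, which serves only as the metathesis handle.

Step 5
Reactants: 7 tert-butyl (2R,4S,5Z)-2,4-dihydroxy-2-methyl-6-phenylhex-5-enoate; 8 2-(bromomethyl)prop-2-enoic acid
Product: 10 tert-butyl (2R,4S,5Z)-4-{[2-(bromomethyl)prop-2-enoyl]oxy}-2-hydroxy-2-methyl-6-phenylhex-5-enoate, via 2-(bromomethyl)acryloyl chloride 9 (not isolated)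
Conditions: 8, (COCl)2, cat. DMF, CH2Cl2, 0 → 25 °C; then 7, i-Pr2NEt, CH2Cl2, −40 → 0 °C
Reagents that add atoms: none
Why: Acyl chloride esterification, selective for the secondary allylic hydroxyl over the hindered tertiary one; the non-nucleophilic base avoids SN2' attack on the bromomethyl acrylate.

Step 6
Reactants: 10 tert-butyl (2R,4S,5Z)-4-{[2-(bromomethyl)prop-2-enoyl]oxy}-2-hydroxy-2-methyl-6-phenylhex-5-enoate
Product: 11 tert-butyl (2R)-3-[(2S)-4-(bromomethyl)-5-oxo-2,5-dihydrofuran-2-yl]-2-hydroxy-2-methylpropanoate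
Conditions: Hoveyda–Grubbs second-generation catalyst RuCl2(=CH-C6H4-2-OiPr)(H2IMes) (5 mol%), CH2Cl2, 40 °C
Reagents that add atoms: none
Why: Ring-closing metathesis between the styryl alkene and the acrylate alkene closes the butenolide and expels styrene; the neutral conditions leave the γ-stereocentre (C8) untouched.

Step 7
Reactants: 12 (2Z)-3-methylpent-2-en-4-yn-1-ol
Product: 13 (2Z)-3-methylpent-2-en-4-ynal
Conditions: activated MnO2, CH2Cl2, 25 °C; solution used at once
Reagents that add atoms: none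
Why: Chemoselective allylic oxidation on neutral, heterogeneous MnO2, which should keep the Z geometry of the trisubstituted alkene.

Step 8
Reactants: 11 tert-butyl (2R)-3-[(2S)-4-(bromomethyl)-5-oxo-2,5-dihydrofuran-2-yl]-2-hydroxy-2-methylpropanoate; 13 (2Z)-3-methylpent-2-en-4-ynal
Product: 14 tert-butyl (2R)-2-hydroxy-3-[(2S,3S)-3-[(1R,2Z)-1-hydroxy-3-methylpent-2-en-4-yn-1-yl]-4-methylidene-5-oxooxolan-2-yl]-2-methylpropanoate
Conditions: indium powder, THF/H2O (1:1), 25 °C
Reagents that add atoms: none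
Why: Indium-mediated Barbier allylation in which the allylindium reagent reacts through its γ-carbon (C7) in a Zimmerman–Traxler chair: addition anti to the C8 side chain gives the 7,8-trans lactone, and the ring-fixed E-type allyl geometry with the aldehyde substituent equatorial gives the anti (6R) carbinol while the exocyclic methylene is regenerated.

Step 9
Reactants: 14 tert-butyl (2R)-2-hydroxy-3-[(2S,3S)-3-[(1R,2Z)-1-hydroxy-3-methylpent-2-en-4-yn-1-yl]-4-methylidene-5-oxooxolan-2-yl]-2-methylpropanoate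
Product: 16 trimethylsilyl (2R)-3-[(2S,3R)-3-[(1R,2Z)-1-[(tert-butyldimethylsilyl)oxy]-3-methylpent-2-en-4-yn-1-yl]-4-methylidene-5-oxooxolan-2-yl]-2-methyl-2-[(trimethylsilyl)oxy]propanoate, via mono-TBS ether 15 (not isolated)
Conditions: TBSOTf (1.05 equiv), 2,6-lutidine, CH2Cl2, −78 °C; then TMSOTf (3.5 equiv), −78 → 25 °C; non-aqueous work-up, used crude
Reagents that add atoms: tert-butyldimethylsilyl triflate, CC(C)(C)[Si](C)(C)OS(=O)(=O)C(F)(F)F; trimethylsilyl triflate, C[Si](C)(C)OS(=O)(=O)C(F)(F)F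
Why: Silyl triflate silylation: at −78 °C TBSOTf takes only the secondary allylic hydroxyl, then TMSOTf caps the tertiary hydroxyl and turns the tert-butyl ester into the trimethylsilyl ester with loss of isobutene (silyl-triflate-mediated tert-butyl ester cleavage).

Step 10
Reactants: 16 trimethylsilyl (2R)-3-[(2S,3R)-3-[(1R,2Z)-1-[(tert-butyldimethylsilyl)oxy]-3-methylpent-2-en-4-yn-1-yl]-4-methylidene-5-oxooxolan-2-yl]-2-methyl-2-[(trimethylsilyl)oxy]propanoate
Product: 20 (4Z,6R,7R,8S,10R)-6-[(tert-butyldimethylsilyl)oxy]-3,10-epoxy-1-oxogermacra-2,4,11(13)-trien-12,8-olide, via acid chloride 17 (not isolated), via macrocyclic silyloxy ynone 18 (not isolated), via macrocyclic hydroxy ynone 19 (not isolated)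
Conditions: (COCl)2, cat. DMF, CH2Cl2, 0 °C, evaporate; then addition over 10 h to PdCl2(PPh3)2 (10 mol%), CuI (20 mol%), Et3N, THF, 25 °C (2 mM); then TBAF/AcOH (1:1), 0 °C
Reagents that add atoms: none
Why: Oxalyl chloride/DMF turns the silyl ester into the acid chloride under neutral conditions; zerovalent palladium inserts into the C–Cl bond, the copper acetylide of the terminal alkyne transmetalates and reductive elimination forms C1–C2, then fluoride frees the C10 oxygen, which adds to C3 of the ynone, and the allenolate is protonated at C2. The closest known reactions are the acyl Sonogashira ynone synthesis and the cyclisation of α'-hydroxy ynones to 3(2H)-furanones. The ten-membered carbocycle closes by intramolecular acyl–alkynyl cross-coupling and the furanone by a transannular 5-endo-dig oxa-Michael addition. No stereocentre is created: C6, C7, C8 and C10 pass through unchanged (C10 is quaternary, so neither ketene formation nor epimerisation is possible) and the C2=C3 geometry is fixed by the five-membered ring. The step needs ring closure to beat oligomerisation and the C10 oxygen, not the C6 oxygen, to attack the ynone; slow addition at high dilution, the Z C4=C5 alkene and the trans-lactone that hold C1 near C2 secure the first, and the robust TBS ether on C6 beside the fluoride-labile TMS ether on C10 secures the second.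

Step 11
Reactants: 20 (4Z,6R,7R,8S,10R)-6-[(tert-butyldimethylsilyl)oxy]-3,10-epoxy-1-oxogermacra-2,4,11(13)-trien-12,8-olide
Product: 21 (4Z,6R,7S,8S,10R)-3,10-epoxy-6-hydroxy-1-oxogermacra-2,4,11(13)-trien-12,8-olide
Conditions: HF·pyridine, pyridine, THF, 0 → 25 °C
Reagents that add atoms: none
Why: Fluoride cleavage of the secondary TBS ether under buffered, non-basic conditions, which should avoid translactonisation of the freed C6 hydroxyl onto the lactone carbonyl.

Step 12
Reactants: 22 (2E)-2-methylbut-2-en-1-ol (tiglyl alcohol)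
Product: 23 [(2R,3R)-2,3-dimethyloxiran-2-yl]methanol
Conditions: Ti(OiPr)4 (10 mol%), D-(−)-diethyl tartrate (12 mol%), t-BuOOH, 4 Å MS, CH2Cl2, −20 °C
Reagents that add atoms: tert-butyl hydroperoxide, CC(C)(C)OO
Why: Sharpless asymmetric epoxidation; D-(−)-tartrate directs oxygen to the face of the E allylic alcohol that gives the (2R,3R)-epoxide, and the E alkene fixes the cis relation of the two methyl groups.

Step 13
Reactants: 23 [(2R,3R)-2,3-dimethyloxiran-2-yl]methanol
Product: 25 (2S,3R)-2,3-dimethyloxirane-2-carboxylic acid, via epoxy aldehyde 24 (not isolated)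
Conditions: RuCl3·3H2O (2 mol%), NaIO4, CCl4/MeCN/H2O, 25 °C
Reagents that add atoms: water, O
Why: RuO4 generated in situ oxidises the primary alcohol through the aldehyde hydrate to the acid without touching the epoxide (ruthenium tetroxide oxidation); the descriptor at C2 changes only through ligand priority.

Step 14
Reactants: 21 (4Z,6R,7S,8S,10R)-3,10-epoxy-6-hydroxy-1-oxogermacra-2,4,11(13)-trien-12,8-olide; 25 (2S,3R)-2,3-dimethyloxirane-2-carboxylic acid
Product: 27 (4Z,6R,7R,8S,10R)-3,10-epoxy-1-oxo-12,8-olidogermacra-2,4,11(13)-trien-6-yl (2S,3R)-2,3-dimethyloxirane-2-carboxylate (CNP0258430.2), via mixed anhydride 26 (not isolated)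
Conditions: 25, 2,4,6-trichlorobenzoyl chloride, Et3N, toluene, 25 °C; then 21, DMAP, 25 °C
Reagents that add atoms: none
Why: Yamaguchi esterification; DMAP transfers the epoxy acyl group from the mixed anhydride to the C6 hydroxyl, and the acid has no α-hydrogen, so it cannot epimerise.

Compound list
1 | 4-phenylbut-3-yn-2-one | CC(=O)C#Cc1ccccc1 | starting material
2 | trimethyl[(4-phenylbut-1-en-3-yn-2-yl)oxy]silane | C=C(O[Si](C)(C)C)C#Cc1ccccc1 | intermediate
3 | tert-butyl 2-oxopropanoate | CC(=O)C(=O)OC(C)(C)C | starting material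
4 | tert-butyl (2R)-2-methyl-4-oxo-6-phenyl-2-[(trimethylsilyl)oxy]hex-5-ynoate | O=C(C#Cc1ccccc1)C[C@@](C)(O[Si](C)(C)C)C(=O)OC(C)(C)C | intermediate
5 | tert-butyl (2R,4S)-4-hydroxy-2-methyl-6-phenyl-2-[(trimethylsilyl)oxy]hex-5-ynoate | O[C@H](C#Cc1ccccc1)C[C@@](C)(O[Si](C)(C)C)C(=O)OC(C)(C)C | intermediate (not isolated)
6 | tert-butyl (2R,4S)-2,4-dihydroxy-2-methyl-6-phenylhex-5-ynoate | O[C@H](C#Cc1ccccc1)C[C@@](C)(O)C(=O)OC(C)(C)C | intermediate
7 | tert-butyl (2R,4S,5Z)-2,4-dihydroxy-2-methyl-6-phenylhex-5-enoate | O[C@H](/C=C\c1ccccc1)C[C@@](C)(O)C(=O)OC(C)(C)C | intermediate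
8 | 2-(bromomethyl)prop-2-enoic acid | C=C(CBr)C(=O)O | starting material
9 | 2-(bromomethyl)prop-2-enoyl chloride | C=C(CBr)C(Cl)=O | intermediate (not isolated)
10 | tert-butyl (2R,4S,5Z)-4-{[2-(bromomethyl)prop-2-enoyl]oxy}-2-hydroxy-2-methyl-6-phenylhex-5-enoate | C=C(CBr)C(=O)O[C@H](/C=C\c1ccccc1)C[C@@](C)(O)C(=O)OC(C)(C)C | intermediate
11 | tert-butyl (2R)-3-[(2S)-4-(bromomethyl)-5-oxo-2,5-dihydrofuran-2-yl]-2-hydroxy-2-methylpropanoate | O=C1O[C@@H](C[C@@](C)(O)C(=O)OC(C)(C)C)C=C1CBr | intermediate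
12 | (2Z)-3-methylpent-2-en-4-yn-1-ol | OC/C=C(C)\C#C | starting material
13 | (2Z)-3-methylpent-2-en-4-ynal | O=C/C=C(C)\C#C | intermediate
14 | tert-butyl (2R)-2-hydroxy-3-[(2S,3S)-3-[(1R,2Z)-1-hydroxy-3-methylpent-2-en-4-yn-1-yl]-4-methylidene-5-oxooxolan-2-yl]-2-methylpropanoate | C=C1C(=O)O[C@@H](C[C@@](C)(O)C(=O)OC(C)(C)C)[C@@H]1[C@H](O)/C=C(C)\C#C | intermediate
15 | tert-butyl (2R)-3-[(2S,3R)-3-[(1R,2Z)-1-[(tert-butyldimethylsilyl)oxy]-3-methylpent-2-en-4-yn-1-yl]-4-methylidene-5-oxooxolan-2-yl]-2-hydroxy-2-methylpropanoate | C=C1C(=O)O[C@@H](C[C@@](C)(O)C(=O)OC(C)(C)C)[C@@H]1[C@H](O[Si](C)(C)C(C)(C)C)/C=C(C)\C#C | intermediate (not isolated)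
16 | trimethylsilyl (2R)-3-[(2S,3R)-3-[(1R,2Z)-1-[(tert-butyldimethylsilyl)oxy]-3-methylpent-2-en-4-yn-1-yl]-4-methylidene-5-oxooxolan-2-yl]-2-methyl-2-[(trimethylsilyl)oxy]propanoate | C=C1C(=O)O[C@@H](C[C@@](C)(O[Si](C)(C)C)C(=O)O[Si](C)(C)C)[C@@H]1[C@H](O[Si](C)(C)C(C)(C)C)/C=C(C)\C#C | intermediate
17 | (2R)-3-[(2S,3R)-3-[(1R,2Z)-1-[(tert-butyldimethylsilyl)oxy]-3-methylpent-2-en-4-yn-1-yl]-4-methylidene-5-oxooxolan-2-yl]-2-methyl-2-[(trimethylsilyl)oxy]propanoyl chloride | C=C1C(=O)O[C@@H](C[C@@](C)(O[Si](C)(C)C)C(Cl)=O)[C@@H]1[C@H](O[Si](C)(C)C(C)(C)C)/C=C(C)\C#C | intermediate (not isolated)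
18 | (4Z,6R,7R,8S,10R)-6-[(tert-butyldimethylsilyl)oxy]-1-oxo-10-[(trimethylsilyl)oxy]germacra-4,11(13)-dien-2-yn-12,8-olide | C=C1C(=O)O[C@H]2C[C@@](C)(O[Si](C)(C)C)C(=O)C#C/C(C)=C\[C@@H](O[Si](C)(C)C(C)(C)C)[C@H]12 | intermediate (not isolated)
19 | (4Z,6R,7R,8S,10R)-6-[(tert-butyldimethylsilyl)oxy]-10-hydroxy-1-oxogermacra-4,11(13)-dien-2-yn-12,8-olide | C=C1C(=O)O[C@H]2C[C@@](C)(O)C(=O)C#C/C(C)=C\[C@@H](O[Si](C)(C)C(C)(C)C)[C@H]12 | intermediate (not isolated)
20 | (4Z,6R,7R,8S,10R)-6-[(tert-butyldimethylsilyl)oxy]-3,10-epoxy-1-oxogermacra-2,4,11(13)-trien-12,8-olide | C=C1C(=O)O[C@H]2C[C@@]3(C)OC(=CC3=O)/C(C)=C\[C@@H](O[Si](C)(C)C(C)(C)C)[C@H]12 | intermediate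
21 | (4Z,6R,7S,8S,10R)-3,10-epoxy-6-hydroxy-1-oxogermacra-2,4,11(13)-trien-12,8-olide | C=C1C(=O)O[C@H]2C[C@@]3(C)OC(=CC3=O)/C(C)=C\[C@@H](O)[C@H]12 | intermediate
22 | (2E)-2-methylbut-2-en-1-ol | C/C=C(\C)CO | starting material
23 | [(2R,3R)-2,3-dimethyloxiran-2-yl]methanol | OC[C@@]1(C)O[C@@H]1C | intermediate
24 | (2S,3R)-2,3-dimethyloxirane-2-carbaldehyde | O=C[C@@]1(C)O[C@@H]1C | intermediate (not isolated)
25 | (2S,3R)-2,3-dimethyloxirane-2-carboxylic acid | OC(=O)[C@@]1(C)O[C@@H]1C | intermediate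
26 | (2S,3R)-2,3-dimethyloxirane-2-carboxylic 2,4,6-trichlorobenzoic anhydride | O=C(OC(=O)c1c(Cl)cc(Cl)cc1Cl)[C@@]1(C)O[C@@H]1C | intermediate (not isolated)
27 | (4Z,6R,7R,8S,10R)-3,10-epoxy-1-oxo-12,8-olidogermacra-2,4,11(13)-trien-6-yl (2S,3R)-2,3-dimethyloxirane-2-carboxylate (CNP0258430.2) | C=C1C(=O)O[C@H]2C[C@@]3(C)OC(=CC3=O)/C(C)=C\[C@@H](OC(=O)[C@@]3(C)O[C@@H]3C)[C@H]12 | target

Total step count: 14. Longest linear sequence: 11 steps (steps 1–6, 8–11 and 14).

Steps most likely to fail

Step 10. Ring closure may lose to intermolecular coupling, or the hindered acyl–palladium species may turn over so slowly that the C10 silyl ether is lost before the ring is closed. The fallback sets out from 16 and comes back at 20; it replaces the acyl coupling by a stepwise alkynylation of an aldehyde. The acid chloride 17, made as in the main route, is reduced with LiAlH(OtBu)3 at −78 °C to α-silyloxy aldehyde F1. This non-enolisable aldehyde is closed onto the terminal alkyne with Zn(OTf)2/Et3N in toluene at high dilution (intramolecular zinc acetylide addition) to give macrocyclic propargylic alcohol F2. Dess–Martin oxidation then gives ynone 18, and TBAF/AcOH converts 18 into 20 as before.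

Step 8. Facial selectivity at the aldehyde carbon (C6) may be eroded by an open transition state in water, and the Z enal may isomerise before it reacts. The fallback sets out from 14 as obtained and comes back at 14. The carbinol mixture is oxidised with Dess–Martin periodinane to enynone F3, and C6 is then set under reagent control by Corey–Bakshi–Shibata reduction (oxazaborolidine enantiomer matched to the 6R alcohol, catecholborane, −78 °C).

Step 2. The conjugated enol silane may add slowly or with poor face selectivity to the bulkier tert-butyl pyruvate chelate. The fallback sets out from 3 and comes back at 4. S-Ethyl thioacetate is converted (LDA, TMSCl, THF, −78 °C) into silyl ketene thioacetal F4, which is used in the same Cu(OTf)2/(R,R)-bis(oxazoline) aldol to give thioester F5. Coupling of F5 with phenylacetylene (PdCl2(dppf), P(2-furyl)3, CuI, Et3N, DMF, 50 °C; thioester–alkyne ynone synthesis) then delivers 4.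

Further compounds
F1 | step 10 | (2R)-3-[(2S,3R)-3-[(1R,2Z)-1-[(tert-butyldimethylsilyl)oxy]-3-methylpent-2-en-4-yn-1-yl]-4-methylidene-5-oxooxolan-2-yl]-2-methyl-2-[(trimethylsilyl)oxy]propanal | C=C1C(=O)O[C@@H](C[C@@](C)(O[Si](C)(C)C)C=O)[C@@H]1[C@H](O[Si](C)(C)C(C)(C)C)/C=C(C)\C#C
F2 | step 10 | (4Z,6R,7R,8S,10R)-6-[(tert-butyldimethylsilyl)oxy]-1-hydroxy-10-[(trimethylsilyl)oxy]germacra-4,11(13)-dien-2-yn-12,8-olide (C1 epimers) | C=C1C(=O)O[C@H]2C[C@@](C)(O[Si](C)(C)C)C(O)C#C/C(C)=C\[C@@H](O[Si](C)(C)C(C)(C)C)[C@H]12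
F3 | step 8 | tert-butyl (2R)-2-hydroxy-2-methyl-3-[(2S,3R)-4-methylidene-3-[(2Z)-3-methylpent-2-en-4-ynoyl]-5-oxooxolan-2-yl]propanoate | C=C1C(=O)O[C@@H](C[C@@](C)(O)C(=O)OC(C)(C)C)[C@@H]1C(=O)/C=C(C)\C#C
F4 | step 2 | {[1-(ethylsulfanyl)ethenyl]oxy}trimethylsilane | C=C(SCC)O[Si](C)(C)C
F5 | step 2 | 1-tert-butyl 4-S-ethyl (2R)-2-methyl-2-[(trimethylsilyl)oxy]-4-thiobutanedioate | CCSC(=O)C[C@@](C)(O[Si](C)(C)C)C(=O)OC(C)(C)C
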